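The ratio [G]/[D] is what a G molecule meets at its fork, and this text follows that ratio through the four set-ups.

all flasks: L 2.0 mM

|  | Q | time | remark |
|---|---|---|---|
| amber | 1.60 mM | 50 s | plug flow through a tube for 50 s, no back-mixing |
| red | 1.60 mM | 50 s | a closed flask charged with all of it at once and left for 50 s |
| blue | 1.60 mM |  | one stirred flow tank at steady state, fed with the mixture as stated, mean residence time 50 s |
| green | 1.60 mM (fed, over 40.0 s) | 50 s | a stirred flask in which Q is dosed at a steady rate over 40.0 s without added volume, worked up at 50 s |

    L → G (k1 = 0.0772 s⁻¹)
    Q → D (k2 = 0.0318 s⁻¹)
    L + G.D ⇌ L.G.D, settled at all times (K3 = 5680 L mol⁻¹)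
    G + D → G.D (k4 = 20.5 L mol⁻¹ s⁻¹)
    2 G → G2 (k5 = 0.788 L mol⁻¹ s⁻¹)

- percentages count the L that a species holds: one G2 or L.G.D counts as two
- G.D is meant together with its L.G.D
- for a step with 2 of a species take k times the square, and two of it per event
- the stated concentrations are those of everything mixed, before any reaction; amounts are the same in each set-up
- the feed brings no volume worth counting
- in an amount of G.D, one L.G.D counts as one G.D
- run time (amber): 50 s

- the set-up with the highest share of G.D in all that became G.D or G2, at the outlet or at the end ("none" if the first two lie within 2 percentage points) (amber / red / blue / green / none)
- share of G.D in all that became G.D or G2, at the outlet or at the end, amber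
- share of G.D in all that became G.D or G2, at the outlet or at the end, red
- share of G.D in all that became G.D or G2, at the outlet or at the end, blue
- share of G.D in all that became G.D or G2, at the outlet or at the end, green

Twice the rate constant of the G2 step over that of the G.D step, 0.0769, is the fork constant f, the inverse of a selectivity factor. Counted by the L held, G enters G2 rather than G.D at odds of f times [G]/[D], so the share of G.D made at a moment is one over one plus those odds.

Amber and red follow one course in time. At the start, L and Q supply G and D in the ratio 3.03. The ratio then falls, because L halves in 9.0 s, faster than Q, which takes 21.8 s. This gives a floor for amber of 81.1%.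

With no consumption, 50 s leaves a ratio of 1.54. Each G.D removes one G and one D, and while G exceeds D this raises the ratio. Leaving aside the L held in L.G.D, the ceiling for amber is 89.4%.

The ratio at 25.0 s, 1.95, tightens this to 87.0% for amber and 87.0% for red. Blue sits at one composition, with a ratio, reckoned without consumption, of 1.62, which gives 88.9%. Reckoned without consumption, green has received the same supply of G as amber by 25.0 s, but its dosed Q gives a ratio of 5.51, which gives 70.2%. The highest hand figure belongs to blue, but its lead over amber and red is smaller than the margin of 2 percentage points, so by the stated rule the hand's answer is none.

The forecast gives amber 86%, inside the bracket, red 86%, blue 89% and green 72%, above the hand's green, and names blue as best: “Dosing Q starves the system of D while G is at its highest”.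

The simulation gives amber 86.2%, red 86.2%, blue 89.1% and green 72.8%, with blue best. At 25.0 s, amber holds G at 67.4% of the L charged and D at 0.630 mM, so f reads a momentary share of 85.9%. Green at that time holds G at 78.7% and D at 0.243 mM, lower in D than amber, and f reads 66.8%.

(All constants are made up, and the outcome is calculated.)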